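**Plan**

1. Labels: isochroman numbering is used for rings A and B (C1 acetal carbon, O2 bridging oxygen, C3 carbinol carbon, C4 acetyl methine, C4a–C8a ring A); ring C is the 1,3-dioxin ring; primed locants belong to the isoquinoline.
2. Cuts: first the aryl acetal bond C1–O–C6′ of ring C (back to a lactol and a free isoquinoline 6′-OH), then ring B at C3–C4 and at O2–C1 (as a lactone), which leaves a homophthalic anhydride and an isoquinoline-7-carbaldehyde.
3. Enabling feature: ring B (C8a and C4a of ring A, C1, O2, C3 and C4) is a 3-aryl-4-acyl isochroman, i.e. the adduct of an enolised homophthalic unit and an aryl aldehyde.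
4. Both halves carry the same arene pattern (OMe, formyl carbon, O, H), so both are drawn from one arylacetic acid, 7, reached from methyl orsellinate by a single lateral lithiation–carboxylation. Forward ring order: pyridine ring of the isoquinoline (step 10), ring B (step 14), ring C (step 19).
5. Stereochemistry: C3 comes from the squaramide catalyst; C1 follows from C3 because only the syn-bridged acetal can close; C4 is set last by kinetic protonation on the convex face, which puts the acetyl group endo (on the isoquinoline side).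
6. All O-protecting groups are acetals, so one acid step unmasks everything; hydrogenolysis is avoided because it would threaten the benzylic C3–O and C1–O bonds.

Key step: step 14

Assumption: the quinine-derived squaramide is taken to deliver the (3R) lactone; if the sense of induction proves opposite, its quinidine-derived pseudoenantiomer is used with nothing else changed.

**Route**

Step 1
Reactants: 1 methyl 2,4-dihydroxy-6-methylbenzoate (methyl orsellinate)
Product: 2 methyl 2-hydroxy-4-(methoxymethoxy)-6-methylbenzoate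
Conditions: MOMCl (1.1 equiv), i-Pr2NEt, CH2Cl2, 0 °C → rt
Reagents that add atoms: chloromethyl methyl ether, COCCl
Why: Williamson-type O-alkylation goes to the free 4-OH only, because the 2-OH is held in a hydrogen bond to the ester and is much less nucleophilic.

Step 2
Reactants: 2 methyl 2-hydroxy-4-(methoxymethoxy)-6-methylbenzoate
Product: 3 methyl 3-formyl-2-hydroxy-4-(methoxymethoxy)-6-methylbenzoate
Conditions: MgCl2, Et3N, (CH2O)n, MeCN, reflux; cold 1 M HCl wash
Reagents that add atoms: formaldehyde (from paraformaldehyde), C=O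
Why: Magnesium-mediated ortho-formylation (Casnati–Skattebøl): the magnesium phenoxide delivers formaldehyde to its only free ortho carbon, C3 between the two oxygens, and a second formaldehyde oxidises the benzylic alkoxide to the aldehyde.

Step 3
Reactants: 3 methyl 3-formyl-2-hydroxy-4-(methoxymethoxy)-6-methylbenzoate
Product: 4 methyl 3-formyl-2-methoxy-4-(methoxymethoxy)-6-methylbenzoate
Conditions: MeI, K2CO3, DMF, 40 °C
Reagents that add atoms: iodomethane, CI
Why: Williamson O-methylation of the remaining phenol, which is acidified by two ortho carbonyl groups so that carbonate in DMF is sufficient.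

Step 4
Reactants: 4 methyl 3-formyl-2-methoxy-4-(methoxymethoxy)-6-methylbenzoate
Product: 5 methyl 3-(1,3-dioxolan-2-yl)-2-methoxy-4-(methoxymethoxy)-6-methylbenzoate
Conditions: Me3SiOCH2CH2OSiMe3, Me3SiOTf (5 mol %), CH2Cl2, −78 → −20 °C; pyridine quench
Reagents that add atoms: 1,2-bis(trimethylsilyloxy)ethane, C[Si](C)(C)OCCO[Si](C)(C)C
Why: Noyori acetalisation converts the hindered, electron-rich aldehyde to its dioxolane at low temperature without cleaving the aryl MOM ether, and the acetal makes this carbon inert to amide bases, Grignard reagents, enolates and hydride.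

Step 5
Reactants: 5 methyl 3-(1,3-dioxolan-2-yl)-2-methoxy-4-(methoxymethoxy)-6-methylbenzoate
Product: 7 2-[4-(1,3-dioxolan-2-yl)-3-methoxy-2-(methoxycarbonyl)-5-(methoxymethoxy)phenyl]acetic acid, via benzylic lithium species 6 (not isolated)
Conditions: LiN(i-Pr)2, THF, −78 °C; CO2; 1 M HCl to pH 4, 0 °C
Reagents that add atoms: carbon dioxide, O=C=O
Why: Lateral lithiation of an ortho-toluate followed by carboxylation: the ester-stabilised benzylic anion forms at −78 °C faster than it self-condenses, and CO2 gives the homophthalic half-ester that feeds both halves of the route.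

Step 6
Reactants: 7 2-[4-(1,3-dioxolan-2-yl)-3-methoxy-2-(methoxycarbonyl)-5-(methoxymethoxy)phenyl]acetic acid
Product: 8 2-(carboxymethyl)-5-(1,3-dioxolan-2-yl)-6-methoxy-4-(methoxymethoxy)benzoic acid
Conditions: KOH, MeOH–H2O, 70 °C; 1 M HCl to pH 3–4, 0 °C
Reagents that add atoms: potassium hydroxide, [K+].[OH-]
Why: Saponification of the hindered benzoate by acyl–oxygen cleavage; the MOM ether and dioxolane are stable to hydroxide and survive the cold, weakly acidic work-up.

Step 7
Reactants: 8 2-(carboxymethyl)-5-(1,3-dioxolan-2-yl)-6-methoxy-4-(methoxymethoxy)benzoic acid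
Product: 9 7-(1,3-dioxolan-2-yl)-8-methoxy-6-(methoxymethoxy)isochromane-1,3-dione
Conditions: DCC, CH2Cl2, 0 °C → rt; filter, use crude
Reagents that add atoms: none
Why: Carbodiimide cyclodehydration of a homophthalic acid closes the six-membered anhydride under neutral conditions that spare the acetal and MOM groups.

Step 8
Reactants: 7 2-[4-(1,3-dioxolan-2-yl)-3-methoxy-2-(methoxycarbonyl)-5-(methoxymethoxy)phenyl]acetic acid
Product: 10 methyl 3-(1,3-dioxolan-2-yl)-2-methoxy-6-{2-[methoxy(methyl)amino]-2-oxoethyl}-4-(methoxymethoxy)benzoate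
Conditions: MeNHOMe·HCl, EDC·HCl, N-methylmorpholine, CH2Cl2, 0 °C → rt
Reagents that add atoms: N,O-dimethylhydroxylamine hydrochloride, CNOC.Cl
Why: Carbodiimide amide coupling of the arylacetic acid gives the Weinreb amide under buffered, near-neutral conditions that leave the methyl ester, the dioxolane and the MOM ether untouched.

Step 9
Reactants: 10 methyl 3-(1,3-dioxolan-2-yl)-2-methoxy-6-{2-[methoxy(methyl)amino]-2-oxoethyl}-4-(methoxymethoxy)benzoate
Product: 11 methyl 3-(1,3-dioxolan-2-yl)-2-methoxy-4-(methoxymethoxy)-6-(2-oxopropyl)benzoate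
Conditions: MeMgBr (1.5 equiv), THF, −20 → 0 °C; aq. NH4Cl
Reagents that add atoms: methylmagnesium bromide, C[Mg]Br
Why: Weinreb ketone synthesis: the chelated magnesium tetrahedral adduct persists until the quench, so the ketone is neither attacked twice nor enolised in the flask, and the di-ortho-substituted benzoate is too hindered to compete at this temperature.

Step 10
Reactants: 11 methyl 3-(1,3-dioxolan-2-yl)-2-methoxy-4-(methoxymethoxy)-6-(2-oxopropyl)benzoate
Product: 12 7-(1,3-dioxolan-2-yl)-8-methoxy-6-(methoxymethoxy)-3-methylisoquinolin-1(2H)-one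
Conditions: NH3 (7 M in MeOH), sealed tube, 70 °C
Reagents that add atoms: ammonia, N
Why: Ammonia condenses with the ketone to an enamine that lactamises onto the ortho ester, the standard keto-ester (isocoumarin) to isoquinolone annulation.

Step 11
Reactants: 12 7-(1,3-dioxolan-2-yl)-8-methoxy-6-(methoxymethoxy)-3-methylisoquinolin-1(2H)-one
Product: 13 7-(1,3-dioxolan-2-yl)-8-methoxy-6-(methoxymethoxy)-3-methylisoquinolin-1-yl trifluoromethanesulfonate
Conditions: (CF3SO2)2O, pyridine, CH2Cl2, −20 → 0 °C
Reagents that add atoms: trifluoromethanesulfonic anhydride, O=S(=O)(OS(=O)(=O)C(F)(F)F)C(F)(F)F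
Why: O-Sulfonylation of the 2-pyridone-type lactam gives the heteroaryl triflate, the handle for removing the C1′ oxygen; pyridine buffers the acid-labile groups.

Step 12
Reactants: 13 7-(1,3-dioxolan-2-yl)-8-methoxy-6-(methoxymethoxy)-3-methylisoquinolin-1-yl trifluoromethanesulfonate
Product: 14 7-(1,3-dioxolan-2-yl)-8-methoxy-6-(methoxymethoxy)-3-methylisoquinoline
Conditions: Pd(OAc)2 (5 mol %), 1,1′-bis(diphenylphosphino)ferrocene (6 mol %), HCO2H, Et3N, DMF, 60 °C
Reagents that add atoms: none
Why: Palladium-catalysed formate reduction of a heteroaryl triflate (oxidative addition to zerovalent palladium, formate exchange, loss of CO2, C–H reductive elimination); the aryl MOM ether and dioxolane are inert in the buffered medium.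

Step 13
Reactants: 14 7-(1,3-dioxolan-2-yl)-8-methoxy-6-(methoxymethoxy)-3-methylisoquinoline
Product: 15 8-methoxy-6-(methoxymethoxy)-3-methylisoquinoline-7-carbaldehyde
Conditions: 1 M HCl (aq)–THF, 0 °C → rt; NaHCO3
Reagents that add atoms: water, O
Why: Acetal hydrolysis; the dioxolane of a 2,6-dioxygenated benzaldehyde hydrolyses far faster than an aryl MOM ether, so cold dilute acid should free the aldehyde only.

Step 14
Reactants: 9 7-(1,3-dioxolan-2-yl)-8-methoxy-6-(methoxymethoxy)isochromane-1,3-dione; 15 8-methoxy-6-(methoxymethoxy)-3-methylisoquinoline-7-carbaldehyde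
Product: 17 (3R,4R)-7-(1,3-dioxolan-2-yl)-8-methoxy-3-[8-methoxy-6-(methoxymethoxy)-3-methylisoquinolin-7-yl]-6-(methoxymethoxy)-1-oxoisochromane-4-carboxylic acid, via anhydride aldol adduct 16 (not isolated)
Conditions: 3-{[3,5-bis(trifluoromethyl)phenyl]amino}-4-{[(8α,9S)-6′-methoxycinchonan-9-yl]amino}cyclobut-3-ene-1,2-dione (10 mol %), t-BuOMe, −15 °C
Reagents that add atoms: none
Why: The quinuclidine nitrogen of the catalyst deprotonates the benzylic CH2 of anhydride 9 while the squaramide N–H bonds hold the enolate and activate the formyl group of 15, so the enolate adds to one aldehyde face and forms the C3–C4 bond (adduct 16). The alkoxide then attacks the aryl-bound anhydride carbonyl and closes ring B by a 6-exo-trig acyl transfer that forms the O2–C1 bond and releases the C4 carboxylic acid. The closest known reaction type is the amine–squaramide-catalysed formal [4+2] cycloaddition of homophthalic anhydrides with aromatic aldehydes (Tamura-type aldol–lactonisation). The C3 stereocentre (R) is set by the catalyst through face selection in the hydrogen-bonded ion pair, while C4 is expected trans to the aryl group but need not be controlled, because any C4 epimer converges in step 20. The step needs one electrophile and one enantioface: the ring A formyl carbon is masked as a dioxolane, aldehyde 15 cannot enolise, only the six-membered lactone can form, and the hindered, weakly basic isoquinoline nitrogen should not compete with the quinuclidine at −15 °C.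

Step 15
Reactants: 17 (3R,4R)-7-(1,3-dioxolan-2-yl)-8-methoxy-3-[8-methoxy-6-(methoxymethoxy)-3-methylisoquinolin-7-yl]-6-(methoxymethoxy)-1-oxoisochromane-4-carboxylic acid
Product: 18 S-ethyl (3R,4R)-7-(1,3-dioxolan-2-yl)-8-methoxy-3-[8-methoxy-6-(methoxymethoxy)-3-methylisoquinolin-7-yl]-6-(methoxymethoxy)-1-oxoisochromane-4-carbothioate
Conditions: EtSH, EDC·HCl, DMAP (cat.), CH2Cl2, 0 °C → rt
Reagents that add atoms: ethanethiol, CCS
Why: Steglich-type thioesterification of the carbodiimide-activated (zwitterionic, self-buffered) acid; a thioester is chosen over an acid chloride so that the isoquinoline nitrogen cannot be N-acylated, and C4 epimerisation here is harmless.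

Step 16
Reactants: 18 S-ethyl (3R,4R)-7-(1,3-dioxolan-2-yl)-8-methoxy-3-[8-methoxy-6-(methoxymethoxy)-3-methylisoquinolin-7-yl]-6-(methoxymethoxy)-1-oxoisochromane-4-carbothioate
Product: 19 (3R,4R)-4-acetyl-7-(1,3-dioxolan-2-yl)-8-methoxy-3-[8-methoxy-6-(methoxymethoxy)-3-methylisoquinolin-7-yl]-6-(methoxymethoxy)isochroman-1-one
Conditions: MeZnI, PdCl2(PPh3)2 (10 mol %), toluene–THF, rt
Reagents that add atoms: methylzinc iodide, C[Zn]I
Why: Fukuyama coupling (C–S oxidative addition to zerovalent palladium, transmetalation from MeZnI, reductive elimination) gives the methyl ketone under neutral conditions that leave the lactone, the acetals and the base-sensitive β-acyloxy ketone untouched.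

Step 17
Reactants: 19 (3R,4R)-4-acetyl-7-(1,3-dioxolan-2-yl)-8-methoxy-3-[8-methoxy-6-(methoxymethoxy)-3-methylisoquinolin-7-yl]-6-(methoxymethoxy)isochroman-1-one
Product: 20 (3R,4R)-7-(1,3-dioxolan-2-yl)-8-methoxy-3-[8-methoxy-6-(methoxymethoxy)-3-methylisoquinolin-7-yl]-6-(methoxymethoxy)-4-(2-methyl-1,3-dioxolan-2-yl)isochroman-1-one
Conditions: Me3SiOCH2CH2OSiMe3, Me3SiOTf (1.3 equiv), CH2Cl2, −78 → −40 °C; pyridine then aq. NaHCO3
Reagents that add atoms: 1,2-bis(trimethylsilyloxy)ethane, C[Si](C)(C)OCCO[Si](C)(C)C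
Why: Noyori ketalisation masks the ketone for the hydride step; slightly more than one equivalent of silyl triflate is used because the isoquinoline nitrogen binds the first, and any MOM group lost here would be removed in step 19 anyway.

Step 18
Reactants: 20 (3R,4R)-7-(1,3-dioxolan-2-yl)-8-methoxy-3-[8-methoxy-6-(methoxymethoxy)-3-methylisoquinolin-7-yl]-6-(methoxymethoxy)-4-(2-methyl-1,3-dioxolan-2-yl)isochroman-1-one
Product: 21 (3R,4R)-7-(1,3-dioxolan-2-yl)-8-methoxy-3-[8-methoxy-6-(methoxymethoxy)-3-methylisoquinolin-7-yl]-6-(methoxymethoxy)-4-(2-methyl-1,3-dioxolan-2-yl)isochroman-1-ol (both C1 epimers)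
Conditions: i-Bu2AlH (2.5 equiv), CH2Cl2, −78 °C; aq. potassium sodium tartrate
Reagents that add atoms: none
Why: Partial reduction of the lactone to the lactol at −78 °C, where the tetrahedral aluminium alkoxide is stable; the ketal, acetal and MOM ethers are inert, and the C1 configuration is left open because C1 is re-formed in step 19.

Step 19
Reactants: 21 (3R,4R)-7-(1,3-dioxolan-2-yl)-8-methoxy-3-[8-methoxy-6-(methoxymethoxy)-3-methylisoquinolin-7-yl]-6-(methoxymethoxy)-4-(2-methyl-1,3-dioxolan-2-yl)isochroman-1-ol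
Product: 23 (1R,3R,4R)-4-acetyl-6-hydroxy-8-methoxy-1,3-[(8-methoxy-3-methylisoquinoline-7,6-diyl)oxy]isochromane-7-carbaldehyde (4-epimer of the target; acetyl exo), via deprotected keto lactol 22 (not isolated)
Conditions: 3 M HCl (aq)–THF (1:3), 40 °C; NaHCO3 to pH 7
Reagents that add atoms: water, O
Why: Aqueous acid cleaves both MOM ethers, the dioxolane and the ketal, and the lactol ionises to the C1 oxocarbenium ion, which the freed 6′-OH traps in a 6-endo-trig acetalisation that closes ring C; only the C1 face syn to the C3 aryl group can be reached, so C1 is set (R) by C3, and N-protonation of the isoquinoline keeps the benzylic C3–O bond from ionising.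

Step 20
Reactants: 23 (1R,3R,4R)-4-acetyl-6-hydroxy-8-methoxy-1,3-[(8-methoxy-3-methylisoquinoline-7,6-diyl)oxy]isochromane-7-carbaldehyde
Product: 25 (1R,3R,4S)-4-acetyl-6-hydroxy-8-methoxy-1,3-[(8-methoxy-3-methylisoquinoline-7,6-diyl)oxy]isochromane-7-carbaldehyde (target; acetyl endo), via bis-silyl enol ether 24 (not isolated)
Conditions: Me3SiOTf, Et3N, CH2Cl2, 0 °C → rt; then Bu4NF/AcOH (1:2), THF, −78 °C
Reagents that add atoms: none
Why: Soft enolisation gives the ring A-conjugated silyl enol ether at the doubly activated C4, and cold buffered protodesilylation then protonates C4 under kinetic control from the convex (O2) face, because the isoquinoline wing and its 8′-methoxy group block the other face; this places the acetyl group endo (4S), and the cold, buffered conditions should prevent re-equilibration to the exo epimer.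

**Compound list**

1 | methyl 2,4-dihydroxy-6-methylbenzoate (methyl orsellinate) | COC(=O)c1c(C)cc(O)cc1O | starting material
2 | methyl 2-hydroxy-4-(methoxymethoxy)-6-methylbenzoate | COC(=O)c1c(C)cc(OCOC)cc1O | intermediate
3 | methyl 3-formyl-2-hydroxy-4-(methoxymethoxy)-6-methylbenzoate | COC(=O)c1c(C)cc(OCOC)c(C=O)c1O | intermediate
4 | methyl 3-formyl-2-methoxy-4-(methoxymethoxy)-6-methylbenzoate | COC(=O)c1c(C)cc(OCOC)c(C=O)c1OC | intermediate
5 | methyl 3-(1,3-dioxolan-2-yl)-2-methoxy-4-(methoxymethoxy)-6-methylbenzoate | COC(=O)c1c(C)cc(OCOC)c(C2OCCO2)c1OC | intermediate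
6 | {[4-(1,3-dioxolan-2-yl)-3-methoxy-2-(methoxycarbonyl)-5-(methoxymethoxy)phenyl]methyl}lithium (benzylic lithium species, not isolated) | COC(=O)c1c(C[Li])cc(OCOC)c(C2OCCO2)c1OC | intermediate
7 | 2-[4-(1,3-dioxolan-2-yl)-3-methoxy-2-(methoxycarbonyl)-5-(methoxymethoxy)phenyl]acetic acid | COC(=O)c1c(CC(=O)O)cc(OCOC)c(C2OCCO2)c1OC | intermediate
8 | 2-(carboxymethyl)-5-(1,3-dioxolan-2-yl)-6-methoxy-4-(methoxymethoxy)benzoic acid | OC(=O)Cc1cc(OCOC)c(C2OCCO2)c(OC)c1C(=O)O | intermediate
9 | 7-(1,3-dioxolan-2-yl)-8-methoxy-6-(methoxymethoxy)isochromane-1,3-dione | COCOc1cc2CC(=O)OC(=O)c2c(OC)c1C3OCCO3 | intermediate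
10 | methyl 3-(1,3-dioxolan-2-yl)-2-methoxy-6-{2-[methoxy(methyl)amino]-2-oxoethyl}-4-(methoxymethoxy)benzoate (Weinreb amide) | COC(=O)c1c(CC(=O)N(C)OC)cc(OCOC)c(C2OCCO2)c1OC | intermediate
11 | methyl 3-(1,3-dioxolan-2-yl)-2-methoxy-4-(methoxymethoxy)-6-(2-oxopropyl)benzoate | COC(=O)c1c(CC(C)=O)cc(OCOC)c(C2OCCO2)c1OC | intermediate
12 | 7-(1,3-dioxolan-2-yl)-8-methoxy-6-(methoxymethoxy)-3-methylisoquinolin-1(2H)-one | COCOc1cc2cc(C)[nH]c(=O)c2c(OC)c1C3OCCO3 | intermediate
13 | 7-(1,3-dioxolan-2-yl)-8-methoxy-6-(methoxymethoxy)-3-methylisoquinolin-1-yl trifluoromethanesulfonate | COCOc1cc2cc(C)nc(OS(=O)(=O)C(F)(F)F)c2c(OC)c1C3OCCO3 | intermediate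
14 | 7-(1,3-dioxolan-2-yl)-8-methoxy-6-(methoxymethoxy)-3-methylisoquinoline | COCOc1cc2cc(C)ncc2c(OC)c1C3OCCO3 | intermediate
15 | 8-methoxy-6-(methoxymethoxy)-3-methylisoquinoline-7-carbaldehyde | COCOc1cc2cc(C)ncc2c(OC)c1C=O | intermediate
16 | (4R)-7-(1,3-dioxolan-2-yl)-4-{(R)-hydroxy[8-methoxy-6-(methoxymethoxy)-3-methylisoquinolin-7-yl]methyl}-8-methoxy-6-(methoxymethoxy)isochromane-1,3-dione (aldol adduct, not isolated) | O[C@@H](c3c(OCOC)cc4cc(C)ncc4c3OC)[C@@H]2C(=O)OC(=O)c1c(OC)c(C5OCCO5)c(OCOC)cc12 | intermediate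
17 | (3R,4R)-7-(1,3-dioxolan-2-yl)-8-methoxy-3-[8-methoxy-6-(methoxymethoxy)-3-methylisoquinolin-7-yl]-6-(methoxymethoxy)-1-oxoisochromane-4-carboxylic acid (trans lactone acid) | COc1c(C5OCCO5)c(OCOC)cc2c1C(=O)O[C@@H](c3c(OCOC)cc4cc(C)ncc4c3OC)[C@@H]2C(=O)O | intermediate
18 | S-ethyl (3R,4R)-7-(1,3-dioxolan-2-yl)-8-methoxy-3-[8-methoxy-6-(methoxymethoxy)-3-methylisoquinolin-7-yl]-6-(methoxymethoxy)-1-oxoisochromane-4-carbothioate | COc1c(C5OCCO5)c(OCOC)cc2c1C(=O)O[C@@H](c3c(OCOC)cc4cc(C)ncc4c3OC)[C@@H]2C(=O)SCC | intermediate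
19 | (3R,4R)-4-acetyl-7-(1,3-dioxolan-2-yl)-8-methoxy-3-[8-methoxy-6-(methoxymethoxy)-3-methylisoquinolin-7-yl]-6-(methoxymethoxy)isochroman-1-one | COc1c(C5OCCO5)c(OCOC)cc2c1C(=O)O[C@@H](c3c(OCOC)cc4cc(C)ncc4c3OC)[C@@H]2C(C)=O | intermediate
20 | (3R,4R)-7-(1,3-dioxolan-2-yl)-8-methoxy-3-[8-methoxy-6-(methoxymethoxy)-3-methylisoquinolin-7-yl]-6-(methoxymethoxy)-4-(2-methyl-1,3-dioxolan-2-yl)isochroman-1-one | COc1c(C5OCCO5)c(OCOC)cc2c1C(=O)O[C@@H](c3c(OCOC)cc4cc(C)ncc4c3OC)[C@@H]2C6(C)OCCO6 | intermediate
21 | (3R,4R)-7-(1,3-dioxolan-2-yl)-8-methoxy-3-[8-methoxy-6-(methoxymethoxy)-3-methylisoquinolin-7-yl]-6-(methoxymethoxy)-4-(2-methyl-1,3-dioxolan-2-yl)isochroman-1-ol (lactol, both C1 epimers) | COc1c(C5OCCO5)c(OCOC)cc2c1C(O)O[C@@H](c3c(OCOC)cc4cc(C)ncc4c3OC)[C@@H]2C6(C)OCCO6 | intermediate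
22 | (3R,4R)-4-acetyl-1,6-dihydroxy-3-(6-hydroxy-8-methoxy-3-methylisoquinolin-7-yl)-8-methoxyisochromane-7-carbaldehyde (deprotected keto lactol, both C1 epimers, not isolated) | COc1c(C=O)c(O)cc2c1C(O)O[C@@H](c3c(O)cc4cc(C)ncc4c3OC)[C@@H]2C(C)=O | intermediate
23 | (1R,3R,4R)-4-acetyl-6-hydroxy-8-methoxy-1,3-[(8-methoxy-3-methylisoquinoline-7,6-diyl)oxy]isochromane-7-carbaldehyde (C3–C7′ bond, C1–O–C6′ bridge; acetyl exo; 4-epimer of the target) | COc1c(C=O)c(O)cc2c1[C@H]1Oc3cc4cc(C)ncc4c(OC)c3[C@H](O1)[C@@H]2C(C)=O | intermediate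
24 | 6-O-trimethylsilyl ether and C4 trimethylsilyl enol ether of 23 (C4=C(OSiMe3)CH3, alkene geometry not defined; not isolated) | COc1c(C=O)c(O[Si](C)(C)C)cc2c1[C@H]1Oc3cc4cc(C)ncc4c(OC)c3[C@H](O1)C2=C(C)O[Si](C)(C)C | intermediate
25 | (1R,3R,4S)-4-acetyl-6-hydroxy-8-methoxy-1,3-[(8-methoxy-3-methylisoquinoline-7,6-diyl)oxy]isochromane-7-carbaldehyde (C3–C7′ bond, C1–O–C6′ bridge; acetyl endo) | COc1c(C=O)c(O)cc2c1[C@H]1Oc3cc4cc(C)ncc4c(OC)c3[C@H](O1)[C@H]2C(C)=O | target

**Step count and risks**

Total step count: 20.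
Longest linear sequence: 18 steps (1–5, 8–13, 14–20); the anhydride branch (steps 6–7) joins at step 14.

Steps most likely to fail:

Step 14. What may go wrong is loss of enantioface control through a background addition promoted by the isoquinoline nitrogen, or sluggish addition to the di-ortho-substituted aldehyde. The fallback sets out from 9 and 15 and gives up catalysis for resolution. The two are combined with i-Pr2NEt in CH2Cl2 (the base-mediated anhydride–aldehyde addition–lactonisation), which gives 17 together with its mirror image, the (3S,4S) trans lactone acid F1. The racemate is resolved by crystallising F2, the salt of 17 with the appropriate enantiomer of 1-phenylethylamine, and cold dilute citric acid returns 17, where the route is rejoined.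

Step 17. What may go wrong is failure of ketal formation at the hindered carbonyl, or cleavage of the acid-labile ethers and ionisation at C3 under the stoichiometric silyl triflate. The fallback sets out from 17 and never exposes a ketone to hydride. i-Bu2AlH (3.5 equiv, −78 °C) reduces the lactone while the acid is protected as its aluminium carboxylate, giving the lactol acid F3. Aqueous HCl/THF then removes all acetal-type groups and closes ring C to the bridged carboxylic acid F4. Steglich thioesterification gives the bridged exo S-ethyl thioester F5, and Fukuyama coupling with MeZnI leads to 23, where the route is rejoined before step 20.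

Step 20. What may go wrong is enolisation towards the methyl group instead of the benzylic methine, or equilibration of the endo ketone back to the more stable exo epimer during work-up. The fallback sets out from 17 and passes through the lactol acid F3, the bridged carboxylic acid F4 and the bridged exo S-ethyl thioester F5, which has a single α-hydrogen. LiN(SiMe3)2 (excess, THF, −78 °C) forms the thioester enolate with no regiochemical choice, and an inverse quench into cold AcOH protonates it on the convex face to give the bridged endo S-ethyl thioester F6. Fukuyama coupling under neutral conditions then forms the methyl ketone with C4 already in place and gives the target 25 directly.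

Further compounds
F1 | step 14 | (3S,4S)-7-(1,3-dioxolan-2-yl)-8-methoxy-3-[8-methoxy-6-(methoxymethoxy)-3-methylisoquinolin-7-yl]-6-(methoxymethoxy)-1-oxoisochromane-4-carboxylic acid (enantiomer of 17) | COc1c(C5OCCO5)c(OCOC)cc2c1C(=O)O[C@H](c3c(OCOC)cc4cc(C)ncc4c3OC)[C@H]2C(=O)O
F2 | step 14 | 1-phenylethylammonium salt of 17 (the amine, a single enantiomer, is drawn without its stereodescriptor) | COc1c(C5OCCO5)c(OCOC)cc2c1C(=O)O[C@@H](c3c(OCOC)cc4cc(C)ncc4c3OC)[C@@H]2C(=O)[O-].CC([NH3+])c1ccccc1
F3 | step 17 | (3R,4R)-7-(1,3-dioxolan-2-yl)-1-hydroxy-8-methoxy-3-[8-methoxy-6-(methoxymethoxy)-3-methylisoquinolin-7-yl]-6-(methoxymethoxy)isochromane-4-carboxylic acid (lactol acid, both C1 epimers) | COc1c(C5OCCO5)c(OCOC)cc2c1C(O)O[C@@H](c3c(OCOC)cc4cc(C)ncc4c3OC)[C@@H]2C(=O)O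
F4 | step 17 | (1R,3R,4R)-7-formyl-6-hydroxy-8-methoxy-1,3-[(8-methoxy-3-methylisoquinoline-7,6-diyl)oxy]isochromane-4-carboxylic acid (bridged acid, carboxyl exo) | COc1c(C=O)c(O)cc2c1[C@H]1Oc3cc4cc(C)ncc4c(OC)c3[C@H](O1)[C@@H]2C(=O)O
F5 | step 17 | S-ethyl (1R,3R,4R)-7-formyl-6-hydroxy-8-methoxy-1,3-[(8-methoxy-3-methylisoquinoline-7,6-diyl)oxy]isochromane-4-carbothioate (bridged thioester, exo) | COc1c(C=O)c(O)cc2c1[C@H]1Oc3cc4cc(C)ncc4c(OC)c3[C@H](O1)[C@@H]2C(=O)SCC
F6 | step 20 | S-ethyl (1R,3R,4S)-7-formyl-6-hydroxy-8-methoxy-1,3-[(8-methoxy-3-methylisoquinoline-7,6-diyl)oxy]isochromane-4-carbothioate (bridged thioester, endo) | COc1c(C=O)c(O)cc2c1[C@H]1Oc3cc4cc(C)ncc4c(OC)c3[C@H](O1)[C@H]2C(=O)SCC
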